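Per day was my unit: I wrote k for the share of the standing substrate lost each day, the pseudo-first-order constant, and for a flask with its substrate in from the start I took the substrate left after a run as exp(−Σk), summed over its days, and the target as the rest of the charge, which fitted the east run's reading at 40.0 d with 56% of target beside 44% of substrate.

| flask | substrate | first nucleophile | solid second nucleophile | temperature | remark | time |
|---|---|---|---|---|---|---|
| east | 0.019 M | 4 equiv | 2 equiv | 55 °C | run made earlier |  |
| west | 0.019 M | 2 equiv | 2 equiv | 70 °C | run made earlier |  |
| north | 0.019 M | 8 equiv | 2 equiv | 55 °C | run made earlier |  |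
| violet | 0.019 M | 4.00 equiv (fed, over 20 d) | 2.00 equiv |  | the addition at 40 °C, then warmed to 70 °C; the feed brings no volume worth counting | 30 d |
| ochre | 0.019 M | 4.00 equiv | 2.00 equiv |  | everything together at the start at 40 °C, warmed to 70 °C at 20 d | 30 d |
| red | 0.019 M | 4.00 equiv (fed, over 20 d) | 2.00 equiv | 70 °C | all else is in the flask from the start; the feed brings no volume worth counting | 30 d |
| amber | 0.019 M (fed, over 20 d) | 4.00 equiv | 2.00 equiv | 70 °C | all else is in the flask from the start; the feed brings no volume worth counting | 30 d |
| grey | 0.019 M | 4.00 equiv (fed, over 50 h) | 2.00 equiv | 70 °C | all else is in the flask from the start; the feed brings no volume worth counting | 30 d |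

| run | time / d | target / % | substrate / % |
|---|---|---|---|
| east | 2.50 | 4 | 94 |
| east | 5.00 | 14 | 90 |
| east | 10.0 | 18 | 82 |
| east | 20.0 | 34 | 66 |
| east | 40.0 | 56 | 44 |
| west | 8.00 | 27 | 72 |
| west | 15.0 | 43 | 57 |
| west | 20.0 | 49 | 48 |
| west | 30.0 | 62 | 30 |
| west | 40.0 | 73 | 25 |
| north | 6.00 | 15 | 86 |
| north | 20.0 | 39 | 59 |
| north | 30.0 | 55 | 43 |
| north | 50.0 | 69 | 29 |
| north | 80.0 | 87 | 13 |

(standard deviation of a reading: 1.5 percentage points)

- the analysis behind the earlier runs scatters by 1.5 percentage points, standard deviation
- at the start none of the solid second nucleophile is in solution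
- a reading or a percentage of target counts all its forms, free or not

- the best flask by amount of target, in percent of the substrate charged; "all alike" if 1.5 percentage points covers them all (violet / ochre / red / amber / grey / all alike)
- amount of target at the end, in percent of the substrate charged, violet
- amount of target at the end, in percent of the substrate charged, ochre
- amount of target at the end, in percent of the substrate charged, red
- amount of target at the end, in percent of the substrate charged, amber
- amount of target at the end, in percent of the substrate charged, grey

From their last readings the east run gave k = 0.0205 d⁻¹, and the north run, with twice the first nucleophile, gave 0.0255 d⁻¹, a gain by a factor of 1.24. So I solved both ends and joined them: I assumed that at a small charge e of first nucleophile k follows e, and that at a large charge k stands at a top value. The curve e/(e+h) joining those ends gave h = 2.56 equiv, the knee charge, at which k is half its top value.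

The west run's reading at 30.0 d gave 0.0401 d⁻¹ at 2 equiv, and the curve, which I carried from 55 °C to 70 °C on trust, raised that by a factor of 1.39 to 0.0558 d⁻¹ for a charge of 4.00 equiv. Two things slowed that rate. Along a steady feed of first nucleophile the same curve averages 0.652 of the full k, so of 30 d grey counted 29.3 d of full days and red 23.0 d. Cold multiplied k by 0.368 from 70 °C to 55 °C, and I took that factor again down to 40 °C, so ochre counted 12.7 d. My own reckoning therefore gave target 80.5% in grey, 72.3% in red and 50.8% in ochre.

The forecast, holding that “the first nucleophile acts sub-linearly”, named grey as best, with 45% for violet, 47% for ochre, 70% for red, 62% for amber and 77% for grey, between 69% and 84%; my figure for grey stood higher than its figure.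

Grey gave 82.1%, more than any other flask, against 50.0% for violet, 50.6% for ochre, 71.2% for red and 68.6% for amber, and grey still held 16.1% of substrate.

    substrate ⇌ intermediate (K = 0.00320, k = 0.00920 h⁻¹, Ea = 118 kJ mol⁻¹, ΔH = −34.0 kJ mol⁻¹)
    second nucleophile + intermediate → other capture product (k = 2.60 M⁻¹ h⁻¹, Ea = 84.0 kJ mol⁻¹)
    crystals ⇌ target, rate k3*(cs3 - [target]) while solid is left; crystals form when [target] > cs3 (solubility = 6.80 mM, k = 0.810 h⁻¹)
    first nucleophile + intermediate → target (k = 17.0 M⁻¹ h⁻¹, Ea = 67.0 kJ mol⁻¹)
    solid second nucleophile ⇌ second nucleophile, rate k5*(cs5 - [second nucleophile]) while solid is left; crystals form when [second nucleophile] > cs5 (solubility = 13.0 mM, k = 0.00780 h⁻¹)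
    (constants at 70 °C)

Taking that 16.1% and scaling its exponent by red's full days over grey's, 0.785, the knee charge put red's substrate at 23.8%, and red held 25.8%. For the same flask as violet with 1.00 equiv of first nucleophile, the curve scaled k by 0.461, which turned violet's 49% of substrate into 72.0%; that neighbour held 77.1%.

All runs come from a simulation on assumed constants; noise was put on by code.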